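The leftover is where we begin: at the last reading of each run, E and G added together fall short of the E charged.

the same everywhere: E 0.17 M; J 0.85 mM

| flask | X | remark | time |
|---|---|---|---|
| birch | 0.17 M | the very flask that is asked about, followed so far |  |
| cedar | 0.34 M | run made earlier |  |
| flask | 0.170 M |  | 2.0 min |

| run | time / s | G / % | E / % |
|---|---|---|---|
| birch | 10.0 | 2.0 | 98.5 |
| birch | 15.0 | 0.9 | 95.9 |
| birch | 20.0 | 2.3 | 95.1 |
| birch | 30.0 | 4.5 | 89.8 |
| birch | 40.0 | 8.0 | 85.5 |
| birch | 50.0 | 13.9 | 82.1 |
| cedar | 10.0 | 0 | 96.1 |
| cedar | 12.0 | 1.9 | 96.5 |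
| cedar | 25.0 | 2.0 | 91.1 |
| cedar | 40.0 | 8.7 | 82.2 |
| cedar | 50.0 | 12.4 | 77.0 |
| cedar | 60.0 | 16.0 | 72.2 |
| cedar | 80.0 | 21.5 | 61.2 |

(readings scatter by 1 percentage point)

- percentages count the E that a species holds: one Q counts as two
- the average divides the monomer in chains by the number of chains begun, living and dead together
- candidate steps: E + L -> G + L; J -> Z; X + E -> D; G + L -> E + L; E + Z -> L + G; 2 E -> Q
- the earlier runs do not show the number of chains; that part of a forecast is a guess

* average number of monomer units in a chain (chains begun, living or dead) at 2.0 min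
* part of the E that has reacted at 2.0 min

Birch and cedar look nearly the same, but cedar holds twice the X. At 50.0 s their G readings, 13.9% and 12.4%, differ by 1.5 percentage points with a scatter of 1 point on each, while their E readings are 82.1% and 77.0%. Cedar's E stands lower because its leftover of 10.6% is larger than birch's 4.00%. We read this as a leak, X + E -> D, which is pseudo-first-order in E while X stays near its charge.

Cedar's last reading, with X taken at its charge and mean E taken midway between the charge and that reading, gives 0.00789 M⁻¹ s⁻¹ as our reading of the leak constant, the leftover per unit of X, per unit of time and per mean fraction of E.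

The forecast gives 74 for dp and 47% for c, and holds that the loss “scales roughly with X, so X + E -> D is the main side reaction”. It puts the side loss at about 11%. Our leak constant, with the forecast's c setting mean E in the asked flask, gives 12.3%, a little more.

The flask gives 73.1 and 47.0%, both within the forecast's margins.

    E + L → G + L, rate k1*[L]*[E] (k = 10.5 M⁻¹ s⁻¹)
    J → Z (k = 0.0267 s⁻¹)
    X + E → D (k = 0.00829 M⁻¹ s⁻¹)
    G + L → E + L, rate k4*[L] as long as [G] is above zero (k = 0.422 s⁻¹)
    E + Z → L + G (k = 1.68 M⁻¹ s⁻¹)
    2 E → Q (k = 1.77 × 10⁻⁵ M⁻¹ s⁻¹)

At 2.00 min in this flask, the step to G uses E 6.9 times as fast as the step to D, and G, each step taken net, is made 2.25 times faster than it is used up. The flask then holds E at 53.0%, G at 34.8% and D at 12.2%, against our 12.3%. A run with another charge of J ends away from the forecast's numbers: the flask with 0.0021 M of J gives 66.8% for c and 48.4 for dp. With that c, the leak constant gives 10.7% there, and the computed D is 10.2%.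

The readings stem from a simulated flask for an exercise; noise was put on by code.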